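The target is disconnected at C1–C8 of ring A (C1, C9, C5, C6, C7, C8). The exploited feature is that C6–C7–C8, with the C8 methyl and homoprenyl groups, is an intact geraniol unit spanning the bridgeheads C5 and C1; ring A can therefore come from an epoxygeranyl chain on the quaternary carbon of a symmetric 1,5-dimethoxycyclohexa-1,4-diene that already carries the C5 prenyl group. One Lewis-acid step opens the (2R,3R)-oxirane at its tertiary carbon with one of two diastereotopic enol ethers, closes ring A and a C7–O–C9 ketal, and fixes C1, C5, C8 and C9. C7–O later becomes geranyl by radical allylation and cross-coupling; C2 oxidation, C1 prenylation and C3 aroylation complete the route.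

Key step: step 6

Remark: locants are those of the bicyclo[3.3.1]nonane core used above (C1 and C5 bridgeheads, C9 the one-carbon bridge, C2–C4 the dione bridge, C8 bonded to C1); the key-step precursor and product agree with the target (C7 retained, C8 inverted) and demand the (2R,3R)-oxirane, so the unnatural D-(−)-tartrate is assumed for the epoxidation, and TMSOTf is taken as catalytic.

Step 1
Reactants: 1 1,3-dimethoxybenzene
Product: 2 1,5-dimethoxycyclohexa-1,4-diene
Conditions: Li, NH3 (l), THF, t-BuOH, −78 °C; then NH4Cl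
Reagents that add atoms: none
Why: Birch reduction: electron transfer and protonation at the positions that leave both methoxy groups on double bonds give the non-conjugated 2,5-dihydroarene, and tert-butanol as proton source avoids over-reduction; no stereocentre is formed.

Step 2
Reactants: 2 1,5-dimethoxycyclohexa-1,4-diene; 3 prenyl bromide
Product: 5 1,5-dimethoxy-6-(3-methylbut-2-en-1-yl)cyclohexa-1,4-diene, via lithiated diene 4 (not isolated)
Conditions: t-BuLi, THF, −78 °C; then 3, −78 → 0 °C
Reagents that add atoms: none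
Why: The C6 methylene lies between both enol ether carbons, so t-BuLi removes it to a methoxy-chelated pentadienyl lithium that undergoes SN2 C-alkylation at its central carbon with the allylic bromide (alkylation of a metallated Birch diene).

Step 3
Reactants: 6 geraniol
Product: 7 (2R,3R)-2,3-epoxygeraniol
Conditions: Ti(OiPr)4 (5 mol%), D-(−)-diethyl tartrate (7 mol%), t-BuOOH, 4 Å MS, CH2Cl2, −20 °C
Reagents that add atoms: tert-butyl hydroperoxide CC(C)(C)OO
Why: Sharpless asymmetric epoxidation is hydroxyl-directed, so only the 2,3-alkene reacts, and the titanium complex of the D-(−)-tartrate delivers oxygen to the face that gives the (2R,3R)-oxirane, the E geometry placing CH2OH and the homoprenyl chain trans.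

Step 4
Reactants: 7 (2R,3R)-2,3-epoxygeraniol
Product: 9 (2S,3R)-2-(bromomethyl)-3-methyl-3-(4-methylpent-3-en-1-yl)oxirane, via epoxy mesylate 8 (not isolated)
Conditions: MsCl, Et3N, CH2Cl2, −10 °C; then LiBr, THF, 0 °C → rt
Reagents that add atoms: lithium bromide [Li+].[Br-]
Why: Sulfonylation of the primary alcohol and SN2 displacement by bromide (Finkelstein-type) occur at the carbinol carbon only, so both oxirane stereocentres are untouched (the C2 descriptor changes to S by priority alone).

Step 5
Reactants: 5 1,5-dimethoxy-6-(3-methylbut-2-en-1-yl)cyclohexa-1,4-diene; 9 (2S,3R)-2-(bromomethyl)-3-methyl-3-(4-methylpent-3-en-1-yl)oxirane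
Product: 11 (2R,3R)-2-{[2,6-dimethoxy-1-(3-methylbut-2-en-1-yl)cyclohexa-2,5-dien-1-yl]methyl}-3-methyl-3-(4-methylpent-3-en-1-yl)oxirane, via lithiated prenyl diene 10 (not isolated)
Conditions: s-BuLi, THF, −78 → −40 °C; then 9, −78 °C
Reagents that add atoms: none
Why: A second metallation at the now tertiary doubly allylic carbon needs the stronger s-BuLi, and the hindered carbanion is alkylated by SN2 at the primary, oxirane-activated bromide to give the quaternary carbon, which is not stereogenic because the two enol ether arms are constitutionally identical.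

Step 6
Reactants: 11 (2R,3R)-2-{[2,6-dimethoxy-1-(3-methylbut-2-en-1-yl)cyclohexa-2,5-dien-1-yl]methyl}-3-methyl-3-(4-methylpent-3-en-1-yl)oxirane
Product: 13 (1S,5S,7R,8R,9R)-4,9-dimethoxy-8-methyl-5-(3-methylbut-2-en-1-yl)-8-(4-methylpent-3-en-1-yl)-7,9-epoxybicyclo[3.3.1]non-3-ene (C7–O–C9 bridged methyl ketal), via silyl ether oxocarbenium triflate 12 (not isolated)
Conditions: TMSOTf (0.3 equiv), 2,6-lutidine, CH2Cl2, −78 °C
Reagents that add atoms: none
Why: Silylation of the oxirane oxygen polarises the tertiary C8–O bond, and the β-carbon of one enol ether (future C1) attacks C8 anti to the leaving oxygen, giving a C7 silyl ether and an O-methyl oxocarbenium at C9 that the C7 oxygen then captures with loss of the silyl group. The closest known reaction type is the Lewis-acid-promoted, epoxide-initiated cation–enol ether cyclisation with heteroatom termination. Ring A closes in a 6-endo opening of the epoxide (both oxirane carbons end up in the ring) through a chair, and the oxolane ring O–C7–C8–C1–C9 closes 5-exo-trig on the oxocarbenium. C8 is set by stereospecific inversion and C7 is carried over unchanged; C1 and C5 are set by the choice of enol ether that the (2R,3R)-oxirane imposes through the chair with the C7–O bond equatorial (only this arm lets the oxygen reach C9), and C9 is set by the geometry of the bridge. The step needs group selectivity between the diastereotopic enol ethers, attack at the tertiary and not the secondary oxirane carbon, and preference for the enol ether over the prenyl-type π bonds; these are secured by the oxirane configuration on the C5 tether, by the cation-stabilising substitution at C8 and by the higher nucleophilicity of the enol ether, while 2,6-lutidine keeps the acid-labile enol ethers intact.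

Step 7
Reactants: 13 bridged methyl ketal
Product: 15 (1S,5S,7R,8R)-7-hydroxy-4-methoxy-8-methyl-5-(3-methylbut-2-en-1-yl)-8-(4-methylpent-3-en-1-yl)bicyclo[3.3.1]non-3-en-9-one, via C7 dimethylborinate 14 (not isolated)
Conditions: Me2BBr, CH2Cl2, −95 °C; then Et3N, aq NaHCO3
Reagents that add atoms: none
Why: Haloborane cleavage of a ketal: the Lewis acid binds the strained ring oxygen, the C9–O bond to C7 breaks to an O-methyl oxocarbenium that bromide demethylates, and hydrolysis of the borinate frees the exo C7 alcohol with its configuration untouched, while the very low temperature and the amine quench spare the methyl enol ether.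

Step 8
Reactants: 15 C7 hydroxy ketone
Product: 17 O-[(1S,5S,7R,8R)-4-methoxy-8-methyl-5-(3-methylbut-2-en-1-yl)-8-(4-methylpent-3-en-1-yl)-9-oxobicyclo[3.3.1]non-3-en-7-yl] S-methyl carbonodithioate, via sodium xanthate 16 (not isolated)
Conditions: NaH, imidazole (cat.), THF, 0 °C; CS2; then MeI, rt
Reagents that add atoms: carbon disulfide S=C=S; iodomethane CI
Why: Xanthate formation by addition of the sodium alkoxide to CS2 and S-methylation (the first stage of a Barton–McCombie sequence) tolerates NaH here because no enolisable hydrogen is present (C1 is a bridgehead, C5 is quaternary) and C2 is still a methylene, so the alkoxide has no retro-Claisen outlet.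

Step 9
Reactants: 17 C7 xanthate
Product: 18 (1S,5S,7R,8S)-4-methoxy-8-methyl-5-(3-methylbut-2-en-1-yl)-8-(4-methylpent-3-en-1-yl)-7-(prop-2-en-1-yl)bicyclo[3.3.1]non-3-en-9-one
Conditions: Bu3SnCH2CH=CH2 (10 equiv), AIBN, PhH, 80 °C
Reagents that add atoms: allyltributylstannane C=CC[Sn](CCCC)(CCCC)CCCC
Why: Keck radical allylation: stannyl radical addition to the thiocarbonyl and fragmentation give the secondary C7 radical, which is trapped by the allylstannane in an SH2′ step on the exo face (the face the oxygen occupied, opposite ring B), placing allyl equatorial on chair ring A, while 5-exo closure onto the C8 homoprenyl alkene would require endo attack or a trans-fused transition state and is further suppressed by the high stannane concentration.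

Step 10
Reactants: 18 C7 allyl enol ether ketone
Product: 19 4-methoxy-8-methyl-5-(3-methylbut-2-en-1-yl)-8-(4-methylpent-3-en-1-yl)-7-(prop-2-en-1-yl)bicyclo[3.3.1]non-3-ene-2,9-dione (stereocentres as in 18)
Conditions: t-BuOOH, PhI(OCOCF3)2, Cs2CO3, EtOAc, −78 → −40 °C
Reagents that add atoms: tert-butyl hydroperoxide CC(C)(C)OO
Why: Allylic oxidation by tert-butylperoxy radicals generated from t-BuOOH and the trivalent iodine reagent: hydrogen abstraction is fastest at C2, the methylene allylic to the electron-rich enol ether, and the resulting C2 peroxide undergoes base-induced Kornblum–DeLaMare fragmentation to the vinylogous ester, the less activated prenyl, homoprenyl and allyl positions remaining intact.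

Step 11
Reactants: 19 C1–H vinylogous ester; 3 prenyl bromide
Product: 21 4-methoxy-8-methyl-1,5-bis(3-methylbut-2-en-1-yl)-8-(4-methylpent-3-en-1-yl)-7-(prop-2-en-1-yl)bicyclo[3.3.1]non-3-ene-2,9-dione (C5, C7, C8 as in 18; prenyl takes the place of the C1 hydrogen), via bridgehead organolithium 20 (not isolated)
Conditions: LiN(iPr)2 (LDA), THF, −78 °C; then 3, −78 → 0 °C
Reagents that add atoms: none
Why: Bridgehead lithiation–alkylation: the C1 hydrogen flanked by the C2 and C9 carbonyls is the kinetically most acidic site towards LDA, and the non-enolisable, configurationally locked bridgehead carbanion is alkylated by prenyl bromide with necessary retention at C1.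

Step 12
Reactants: 21 C7 allyl dione
Product: 22 4-methoxy-8-methyl-1,5-bis(3-methylbut-2-en-1-yl)-8-(4-methylpent-3-en-1-yl)-7-[(2Z)-3-(4,4,5,5-tetramethyl-1,3,2-dioxaborolan-2-yl)but-2-en-1-yl]bicyclo[3.3.1]non-3-ene-2,9-dione (boron trans to the chain)
Conditions: isopropenylboronic acid pinacol ester (5 equiv), second-generation Grubbs catalyst (10 mol%), CH2Cl2, 40 °C
Reagents that add atoms: 4,4,5,5-tetramethyl-2-(prop-1-en-2-yl)-1,3,2-dioxaborolane CC(=C)B1OC(C)(C)C(C)(C)O1
Why: Olefin cross-metathesis between the only monosubstituted alkene and the 1,1-disubstituted alkenylboronate, which does not homodimerise; the trisubstituted prenyl-type alkenes react far more slowly, and the bulky boronate ends up trans to the chain (Z descriptor, methyl cis to C1′).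

Step 13
Reactants: 22 alkenyl boronate
Product: 23 7-[(2E)-3-iodobut-2-en-1-yl]-4-methoxy-8-methyl-1,5-bis(3-methylbut-2-en-1-yl)-8-(4-methylpent-3-en-1-yl)bicyclo[3.3.1]non-3-ene-2,9-dione
Conditions: NaOH (aq), THF, 0 °C; then I2, 0 °C
Reagents that add atoms: iodine II
Why: Iododeboronation of the hydroxide ate complex replaces boron by iodine at the same carbon with retention of alkene geometry, so iodine stays trans to the chain; the C9 ketone is now shielded by two quaternary bridgeheads and the short, cold exposure limits attack of base or iodine elsewhere.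

Step 14
Reactants: 23 alkenyl iodide
Product: 24 7-[(2E)-3,7-dimethylocta-2,6-dien-1-yl]-4-methoxy-8-methyl-1,5-bis(3-methylbut-2-en-1-yl)-8-(4-methylpent-3-en-1-yl)bicyclo[3.3.1]non-3-ene-2,9-dione
Conditions: Me2C=CHCH2CH2ZnBr (from 5-bromo-2-methylpent-2-ene, Zn, LiCl, THF), Pd(dppf)Cl2 (5 mol%), THF, 40 °C
Reagents that add atoms: (4-methylpent-3-en-1-yl)zinc bromide CC(C)=CCC[Zn]Br
Why: Negishi coupling: oxidative addition of the alkenyl iodide to zerovalent palladium and reductive elimination both retain geometry, so the homoprenyl group ends up trans to C1′ and the side chain is (E)-geranyl, and the alkylzinc halide does not add to the ketone or the vinylogous ester.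

Step 15
Reactants: 25 3-hydroxybenzoic acid
Product: 26 tert-butyldimethylsilyl 3-[(tert-butyldimethylsilyl)oxy]benzoate
Conditions: TBSCl (2.2 equiv), imidazole, DMF, rt
Reagents that add atoms: tert-butylchlorodimethylsilane CC(C)(C)[Si](C)(C)Cl
Why: Silylation of both acidic hydroxyl groups (phenol and carboxylic acid) with the silyl chloride and imidazole.

Step 16
Reactants: 26 bis-silylated acid
Product: 27 3-[(tert-butyldimethylsilyl)oxy]benzoyl chloride
Conditions: (COCl)2, DMF (cat.), CH2Cl2, 0 °C → rt
Reagents that add atoms: oxalyl chloride O=C(Cl)C(Cl)=O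
Why: A silyl ester reacts with the chloroiminium species from oxalyl chloride and DMF to give the acid chloride and the silyl chloride under neutral conditions, which leaves the aryl silyl ether intact.

Step 17
Reactants: 24 C7 geranyl vinylogous ester; 27 3-[(tert-butyldimethylsilyl)oxy]benzoyl chloride
Product: 29 3-{3-[(tert-butyldimethylsilyl)oxy]benzoyl}-7-[(2E)-3,7-dimethylocta-2,6-dien-1-yl]-4-methoxy-8-methyl-1,5-bis(3-methylbut-2-en-1-yl)-8-(4-methylpent-3-en-1-yl)bicyclo[3.3.1]non-3-ene-2,9-dione, via C3 vinyllithium 28 (not isolated)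
Conditions: lithium 2,2,6,6-tetramethylpiperidide (LiTMP), THF, −78 °C; then 27, −78 → −40 °C
Reagents that add atoms: none
Why: With both bridgeheads substituted the only acidic site is the C3 vinyl hydrogen between carbonyl and methoxy, so directed lithiation by LiTMP gives the C3 vinyllithium, which is C-acylated by the aroyl chloride (acylation of a lithiated vinylogous ester).

Step 18
Reactants: 29 O-methyl, O-silyl protected target
Product: 30 CNP0285073.1, (1S,5S,7R,8S)-7-[(2E)-3,7-dimethylocta-2,6-dien-1-yl]-4-hydroxy-3-(3-hydroxybenzoyl)-8-methyl-1,5-bis(3-methylbut-2-en-1-yl)-8-(4-methylpent-3-en-1-yl)bicyclo[3.3.1]non-3-ene-2,9-dione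
Conditions: LiOH, dioxane/H2O, 90 °C; then 1 M HCl
Reagents that add atoms: water O (delivered as hydroxide from lithium hydroxide [Li+].[OH-])
Why: Hydroxide adds to C4 and expels methoxide (addition–elimination on the vinylogous ester) to give the enolised β-triketone as its stabilised lithium enolate, which protects the ring from retro-Claisen cleavage, and the same base cleaves the aryl silyl ether; acidification then gives the target with C1, C5, C7 and C8 untouched.

Compound list
1 | 1,3-dimethoxybenzene | COc1cccc(OC)c1 | starting material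
2 | 1,5-dimethoxycyclohexa-1,4-diene | COC1=CCC=C(OC)C1 | intermediate
3 | prenyl bromide (1-bromo-3-methylbut-2-ene) | CC(C)=CCBr | starting material
4 | (2,6-dimethoxycyclohexa-2,5-dien-1-yl)lithium | [Li]C1C(OC)=CCC=C1OC | intermediate (not isolated)
5 | 1,5-dimethoxy-6-(3-methylbut-2-en-1-yl)cyclohexa-1,4-diene | COC1=CCC=C(OC)C1CC=C(C)C | intermediate
6 | geraniol | CC(C)=CCC/C(C)=C/CO | starting material
7 | [(2R,3R)-3-methyl-3-(4-methylpent-3-en-1-yl)oxiran-2-yl]methanol | OC[C@H]1O[C@]1(C)CCC=C(C)C | intermediate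
8 | [(2R,3R)-3-methyl-3-(4-methylpent-3-en-1-yl)oxiran-2-yl]methyl methanesulfonate | CS(=O)(=O)OC[C@H]1O[C@]1(C)CCC=C(C)C | intermediate (not isolated)
9 | (2S,3R)-2-(bromomethyl)-3-methyl-3-(4-methylpent-3-en-1-yl)oxirane | BrC[C@H]1O[C@]1(C)CCC=C(C)C | intermediate
10 | [2,6-dimethoxy-1-(3-methylbut-2-en-1-yl)cyclohexa-2,5-dien-1-yl]lithium | [Li]C1(CC=C(C)C)C(OC)=CCC=C1OC | intermediate (not isolated)
11 | (2R,3R)-2-{[2,6-dimethoxy-1-(3-methylbut-2-en-1-yl)cyclohexa-2,5-dien-1-yl]methyl}-3-methyl-3-(4-methylpent-3-en-1-yl)oxirane | COC1=CCC=C(OC)C1(CC=C(C)C)C[C@H]2O[C@]2(C)CCC=C(C)C | intermediate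
12 | C7 trimethylsilyl ether, C9 O-methyl oxocarbenium triflate of the ring-A-closed bicycle | C[Si](C)(C)O[C@@H]1C[C@]2(CC=C(C)C)C(=[O+]C)[C@@H](CC=C2OC)[C@@]1(C)CCC=C(C)C.[O-]S(=O)(=O)C(F)(F)F | intermediate (not isolated)
13 | (1S,5S,7R,8R,9R)-4,9-dimethoxy-8-methyl-5-(3-methylbut-2-en-1-yl)-8-(4-methylpent-3-en-1-yl)-7,9-epoxybicyclo[3.3.1]non-3-ene (C8 methyl exo on ring A) | O3[C@@H]1C[C@]2(CC=C(C)C)[C@@]3(OC)[C@@H](CC=C2OC)[C@@]1(C)CCC=C(C)C | intermediate
14 | C7 O-dimethylborinate of 15 | CB(C)O[C@@H]1C[C@]2(CC=C(C)C)C(=O)[C@@H](CC=C2OC)[C@@]1(C)CCC=C(C)C | intermediate (not isolated)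
15 | (1S,5S,7R,8R)-7-hydroxy-4-methoxy-8-methyl-5-(3-methylbut-2-en-1-yl)-8-(4-methylpent-3-en-1-yl)bicyclo[3.3.1]non-3-en-9-one (hydroxyl exo) | O[C@@H]1C[C@]2(CC=C(C)C)C(=O)[C@@H](CC=C2OC)[C@@]1(C)CCC=C(C)C | intermediate
16 | sodium O-alkyl carbonodithioate of 15 | [Na+].[S-]C(=S)O[C@@H]1C[C@]2(CC=C(C)C)C(=O)[C@@H](CC=C2OC)[C@@]1(C)CCC=C(C)C | intermediate (not isolated)
17 | O-[(1S,5S,7R,8R)-4-methoxy-8-methyl-5-(3-methylbut-2-en-1-yl)-8-(4-methylpent-3-en-1-yl)-9-oxobicyclo[3.3.1]non-3-en-7-yl] S-methyl carbonodithioate | CSC(=S)O[C@@H]1C[C@]2(CC=C(C)C)C(=O)[C@@H](CC=C2OC)[C@@]1(C)CCC=C(C)C | intermediate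
18 | (1S,5S,7R,8S)-4-methoxy-8-methyl-5-(3-methylbut-2-en-1-yl)-8-(4-methylpent-3-en-1-yl)-7-(prop-2-en-1-yl)bicyclo[3.3.1]non-3-en-9-one (allyl exo) | C=CC[C@@H]1C[C@]2(CC=C(C)C)C(=O)[C@@H](CC=C2OC)[C@@]1(C)CCC=C(C)C | intermediate
19 | 4-methoxy-8-methyl-5-(3-methylbut-2-en-1-yl)-8-(4-methylpent-3-en-1-yl)-7-(prop-2-en-1-yl)bicyclo[3.3.1]non-3-ene-2,9-dione (stereocentres as in 18) | C=CC[C@@H]1C[C@]2(CC=C(C)C)C(=O)[C@@H](C(=O)C=C2OC)[C@@]1(C)CCC=C(C)C | intermediate
20 | C1 bridgehead lithium derivative of 19 | C=CC[C@@H]1C[C@]2(CC=C(C)C)C(=O)[C@@]([Li])(C(=O)C=C2OC)[C@@]1(C)CCC=C(C)C | intermediate (not isolated)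
21 | 4-methoxy-8-methyl-1,5-bis(3-methylbut-2-en-1-yl)-8-(4-methylpent-3-en-1-yl)-7-(prop-2-en-1-yl)bicyclo[3.3.1]non-3-ene-2,9-dione | C=CC[C@@H]1C[C@]2(CC=C(C)C)C(=O)[C@@](CC=C(C)C)(C(=O)C=C2OC)[C@@]1(C)CCC=C(C)C | intermediate
22 | 7-[(2Z)-3-(4,4,5,5-tetramethyl-1,3,2-dioxaborolan-2-yl)but-2-en-1-yl] analogue of 21 | CC1(C)OB(/C(C)=C/C[C@@H]2C[C@]3(CC=C(C)C)C(=O)[C@@](CC=C(C)C)(C(=O)C=C3OC)[C@@]2(C)CCC=C(C)C)OC1(C)C | intermediate
23 | 7-[(2E)-3-iodobut-2-en-1-yl] analogue of 21 | I/C(C)=C/C[C@@H]1C[C@]2(CC=C(C)C)C(=O)[C@@](CC=C(C)C)(C(=O)C=C2OC)[C@@]1(C)CCC=C(C)C | intermediate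
24 | 7-[(2E)-3,7-dimethylocta-2,6-dien-1-yl]-4-methoxy-8-methyl-1,5-bis(3-methylbut-2-en-1-yl)-8-(4-methylpent-3-en-1-yl)bicyclo[3.3.1]non-3-ene-2,9-dione | CC(C)=CCC/C(C)=C/C[C@@H]1C[C@]2(CC=C(C)C)C(=O)[C@@](CC=C(C)C)(C(=O)C=C2OC)[C@@]1(C)CCC=C(C)C | intermediate
25 | 3-hydroxybenzoic acid | OC(=O)c1cccc(O)c1 | starting material
26 | tert-butyldimethylsilyl 3-[(tert-butyldimethylsilyl)oxy]benzoate | CC(C)(C)[Si](C)(C)OC(=O)c1cccc(O[Si](C)(C)C(C)(C)C)c1 | intermediate
27 | 3-[(tert-butyldimethylsilyl)oxy]benzoyl chloride | ClC(=O)c1cccc(O[Si](C)(C)C(C)(C)C)c1 | intermediate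
28 | C3 vinyllithium derivative of 24 | CC(C)=CCC/C(C)=C/C[C@@H]1C[C@]2(CC=C(C)C)C(=O)[C@@](CC=C(C)C)(C(=O)C([Li])=C2OC)[C@@]1(C)CCC=C(C)C | intermediate (not isolated)
29 | 3-{3-[(tert-butyldimethylsilyl)oxy]benzoyl} derivative of 24 | CC(C)=CCC/C(C)=C/C[C@@H]1C[C@]2(CC=C(C)C)C(=O)[C@@](CC=C(C)C)(C(=O)C(C(=O)c3cccc(O[Si](C)(C)C(C)(C)C)c3)=C2OC)[C@@]1(C)CCC=C(C)C | intermediate
30 | CNP0285073.1, (1S,5S,7R,8S)-7-[(2E)-3,7-dimethylocta-2,6-dien-1-yl]-4-hydroxy-3-(3-hydroxybenzoyl)-8-methyl-1,5-bis(3-methylbut-2-en-1-yl)-8-(4-methylpent-3-en-1-yl)bicyclo[3.3.1]non-3-ene-2,9-dione | CC(C)=CCC/C(C)=C/C[C@@H]1C[C@]2(CC=C(C)C)C(=O)[C@@](CC=C(C)C)(C(=O)C(C(=O)c3cccc(O)c3)=C2O)[C@@]1(C)CCC=C(C)C | target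

Total step count: 18. Longest linear sequence: 14 steps from 1,3-dimethoxybenzene (steps 1, 2, 5–14, 17, 18); steps 3–4 and 15–16 are side branches.

Steps most likely to fail

Step 6. The developing C8 cation may be captured by the C5 prenyl π bond in a competing six-membered closure, or the silylated oxirane may lose a proton to give an allylic silyl ether before the enol ether attacks. The fallback carries C5 as a less nucleophilic allyl group and converts it into prenyl after the ring is closed. It sets out from 2: lithiation with t-BuLi and alkylation with allyl bromide should give 6-allyl-1,5-dimethoxycyclohexa-1,4-diene F1. A second lithiation with s-BuLi and alkylation with 9 should give the allyl analogue of the cyclisation precursor F2. The same silyl triflate cyclisation should give the 5-allyl bridged ketal F3. Cross-metathesis of F3 with 2-methyl-2-butene (second-generation Grubbs catalyst, CH2Cl2, 40 °C) should turn allyl into prenyl and rejoin the route at 13.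

Step 13. Electrophilic iodine may attack the prenyl-type alkenes or the C3 position of the vinylogous ester, and aqueous hydroxide may begin to cleave the vinylogous ester. The fallback avoids the iodide and uses boron as the nucleophile. It sets out from 22: a Suzuki–Miyaura coupling with the primary alkyl bromide 5-bromo-2-methylpent-2-ene (Pd(OAc)2, P(t-Bu)2Me, KOt-Bu, tert-amyl alcohol, rt) should form the same C3′–C4′ bond with retention of geometry and come back to the route at 24. No new compound is made.

Step 11. Deprotonation may occur at the C3 vinyl position instead of, or together with, the C1 bridgehead, which would lead to C3 prenylation or mixtures. The fallback blocks C3 with a silyl group. It sets out from 19: LiTMP with TMSCl present in situ at −78 °C should give the 3-trimethylsilyl vinylogous ester F4. LDA and prenyl bromide should then alkylate only the bridgehead and give the 1-prenyl-3-trimethylsilyl compound F5. Desilylation with Bu4NF in THF should return to the route at 21.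

Further compounds
F1 | step 6 | 6-allyl-1,5-dimethoxycyclohexa-1,4-diene | COC1=CCC=C(OC)C1CC=C
F2 | step 6 | (2R,3R)-2-{[2,6-dimethoxy-1-(prop-2-en-1-yl)cyclohexa-2,5-dien-1-yl]methyl}-3-methyl-3-(4-methylpent-3-en-1-yl)oxirane | COC1=CCC=C(OC)C1(CC=C)C[C@H]2O[C@]2(C)CCC=C(C)C
F3 | step 6 | 5-(prop-2-en-1-yl) analogue of bridged ketal 13 | O3[C@@H]1C[C@]2(CC=C)[C@@]3(OC)[C@@H](CC=C2OC)[C@@]1(C)CCC=C(C)C
F0 | step 13 | none | none
F4 | step 11 | 3-trimethylsilyl derivative of 19 | C=CC[C@@H]1C[C@]2(CC=C(C)C)C(=O)[C@@H](C(=O)C([Si](C)(C)C)=C2OC)[C@@]1(C)CCC=C(C)C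
F5 | step 11 | 3-trimethylsilyl derivative of 21 | C=CC[C@@H]1C[C@]2(CC=C(C)C)C(=O)[C@@](CC=C(C)C)(C(=O)C([Si](C)(C)C)=C2OC)[C@@]1(C)CCC=C(C)C
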